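## Structural features

The target 15 is a 3-substituted isochroman-1-one (3,4-dihydroisocoumarin). A benzene ring (C4a, C5, C6, C7, C8, C8a) is fused to a six-membered δ-lactone (C1, O2, C3, C4), with free phenols at C6 and C8; the C8 hydroxyl is hydrogen-bonded to the C1 carbonyl. C3 carries an unbranched undecyl chain (C1'–C11') whose only functional group is the secondary alcohol at C6'. The two stereocentres, C3 (R) and C6' (S), are not neighbours: five methylene groups lie between them, so neither can steer the formation of the other. Sensitive points are the lactone (opened by alkoxide or hydroxide, reclosed by acid), the electron-rich resorcinol once unmasked (oxidation in base, attack by electrophiles) and, in the intermediates, a terminal olefin that has to survive an aromatic bromination and a palladium step. C3 is the easy centre, because it sits two atoms from the arene and can be bought as a three-carbon epoxide. The real difficulty is C6': its two carbon substituents, a pentyl group and the pentamethylene tether, are identical over five atoms, so no reduction or addition that reads steric size can tell its faces apart. The key step therefore creates C6' as a prochiral, oxygen-bearing radical and joins it to C5', the terminal carbon of the C4'=C5' olefin of lactone 9, under a chiral nickel catalyst that recognises the oxygen substituent and not the chains.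

## Logic of the disconnections

15 ⇒ 13 (through 14). No skeletal bond is cut; the O–benzyl bonds at C6 and C8 and the O–acyl bond at C6' are put back. This masks the oxidisable resorcinol and keeps the C6' oxygen in the form in which the coupling delivers it. The forward demand is that hydrogenolysis and ester cleavage spare the lactone or let it reclose on acidification.

13 ⇒ 9 + 12. The C5'–C6' bond is cut. The cut lies at the difficult centre, splits the chain into a terminal olefin and a C6 unit functionalised at its first carbon, and keeps C6' out of every earlier intermediate. The forward step must form a C(sp3)–C(sp3) bond with linear regiochemistry and set C6' by catalyst control, independently of C3.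

12 ⇒ 10 + 11. The C6'–Br and C6'–O bonds are cut, the reverse of adding an acyl bromide across an aldehyde carbonyl. Both pieces are bulk chemicals, and the racemic nature of 12 does no harm because the coupling is stereoconvergent. The only demand is that 12 forms cleanly enough to be used without purification.

9 ⇒ 8. The C8a–C1 and C1–O2 bonds are cut, removing one carbon monoxide. The lactone becomes an aryl bromide with a pendant secondary alcohol in which C3 is already in place. The forward carbonylation must outrun direct aryl C–O coupling and leave the olefin alone.

8 ⇒ 7. The C8a–Br bond is cut. This uses the innate preference of a 3,5-dialkoxy-alkylbenzene for substitution ortho to the alkyl group and para to one alkoxy group. The demand is that bromine attacks the arene much faster than the remote olefin and only once.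

7 ⇒ 4 + 5 (through 6). The C4–C4a bond is cut. This separates the arene from the whole aliphatic part and traces C3 to a terminal epoxide. The aryl nucleophile must attack only the unsubstituted epoxide carbon, so that the configuration of C3 is carried over unchanged.

4 ⇒ 1 + 2 (through 3). The C1'–C2' bond is cut. The stereocentre is reduced to a commercial three-carbon chiral-pool epoxide, which avoids a resolution that would discard half of a racemate. The nucleophile must open the epoxide and not displace chloride directly, because the two modes lead to opposite enantiomers of 4.

## Other disconnections considered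

Alternative 1: The aromatic ring itself is taken apart at C4a–C5 and C8–C8a. This leads back to the alkynoate methyl (5R,11S)-5,11-bis(tert-butyldimethylsilyloxy)hexadec-2-ynoate A2 and the diene 1-methoxy-1,3-bis(trimethylsilyloxy)buta-1,3-diene A3. Forward, a thermal Diels–Alder reaction followed by aromatisation and loss of the trimethylsilyl groups would give the resorcylate methyl 2-[(2R,8S)-2,8-bis(tert-butyldimethylsilyloxy)tridecyl]-4,6-dihydroxybenzoate A1; fluoride and acid would then close the lactone.
- In its favour: the polarity of A2 and A3 places the ester next to the C8 oxygen and the chain next to C5 without any arene halogenation, carbon monoxide or benzyl ethers. On control of the aromatic substitution pattern this plan is the equal of the chosen one and arguably the better.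
- Against it: both stereocentres must already be present in A2, so the C6' problem is only moved into an acyclic precursor, where it still needs its own asymmetric C–C bond formation.
- Against it: an alkyl-substituted alkynoate is a sluggish dienophile and would need forcing temperatures, under which the propargylic C4 methylene of A2 may isomerise to an allenoate.
- Comparison: the ring construction is pericyclic and convergent, but the route to A2 alone should be about as long as the whole chosen sequence. The chosen plan buys the ring and spends its one demanding step on the hard centre.

Alternative 2: The O2–C3 bond is cut, leading to the allylic carbonate (E)-2-[4-(methoxycarbonyloxy)but-2-en-1-yl]-4,6-dimethoxybenzoic acid A5. Forward, [Ir(cod)Cl]2 with a chiral phosphoramidite would ionise the carbonate and the carboxylate would close onto the internal allyl terminus to give (S)-6,8-dimethoxy-3-vinylisochroman-1-one A4. Its descriptor is S only because vinyl outranks C4; the spatial arrangement is that of (R)-C3 in 15.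
- In its favour: C3 is set catalytically from an achiral precursor in the same event that closes the ring, and the six-membered closure is the branched mode that monovalent iridium allyl chemistry prefers. As a way of making C3 this is more elegant than the chiral-pool purchase of the chosen route and its equal in step count for that centre.
- Against it: A4 ends at C2'. Nine carbons including C6' still have to be attached, for example by cross-metathesis with (S)-undec-1-en-6-ol A6, which needs its own asymmetric synthesis.
- Against it: the resulting allylic lactone must be hydrogenated without hydrogenolysis of the allylic C3–O2 bond, and A4 is an allylic ester that could re-ionise and lose enantiopurity.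
- Against it: the methyl ethers require a harsh Lewis-acid demethylation in the presence of the C6' alcohol.
- Comparison: the mechanism (outer-sphere attack on an allyl–iridium complex) is well understood, but the plan leaves the hard centre unsolved and should be longer overall.

Alternative 3: The same bonds as in step 4 of the chosen route are cut (C8a–C1 and C1–O2), but from a C–H instead of a C–Br precursor: (2R,8S)-1-[3,5-bis(benzyloxy)phenyl]-8-(tert-butyldimethylsilyloxy)tridecan-2-ol A8. Forward, Pd(OAc)2 (divalent palladium) under carbon monoxide with an oxidant such as AgOAc would bind the C3 hydroxyl, cleave the ortho C–H bond, insert CO and release (R)-6,8-bis(benzyloxy)-3-[(S)-6-(tert-butyldimethylsilyloxy)undecyl]isochroman-1-one A7.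
- In its favour: the bromination is saved, so the question of bromine against olefin never arises, and the two ortho positions of A8 are equivalent. For the lactone closure this is one step shorter than the chosen route, a point on which it is the better.
- Against it: hydroxyl-directed C–H carbonylation is established for tertiary and strongly hindered alcohols. A8 is a secondary carbinol whose palladium alkoxide can undergo β-hydride elimination to the ketone under the oxidising conditions.
- Against it: the C–H bond to be cleaved lies between the tether and a benzyloxy group, and the electron-rich arene meets a stoichiometric oxidant.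
- Against it: C6' must already be in place in A8, so the hard centre needs a separate solution earlier in the route.
- Comparison: the chosen route pays one extra step for a zerovalent-palladium carbonylation of a C–Br bond, which does not depend on the nature of the carbinol.

Key step: step 5

Remark on the chemistry: the sense of induction at C6' is taken to depend on the ligand alone. "Chiral bis(oxazoline)" below means the enantiomer that gives the (S)-carbinol ester from a simple 1-alkene; both antipodes are accessible and the sense is to be confirmed on a model olefin before 9 is committed.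

## Route

Step 1
Reactants: 1 (R)-2-(chloromethyl)oxirane [(R)-epichlorohydrin]; 2 but-3-en-1-ylmagnesium bromide (commercial solution in THF)
Product: 4 (R)-2-(pent-4-en-1-yl)oxirane, via (R)-1-chlorohept-6-en-2-ol 3 (not isolated)
Conditions: 2 (1.15 equiv), CuI (5 mol%), THF, −40 → −10 °C; then 4 M aq NaOH, rt, same flask; extraction, distillation
Reagents that add atoms: none
Why: Copper-catalysed Grignard opening of the epoxide at its unsubstituted carbon forms C1'–C2' without touching the C–O stereocentre, and hydroxide then closes the chlorohydrin by intramolecular Williamson displacement of chloride, so (R)-1 should give (R)-4 with the configuration carried over.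

Step 2
Reactants: 4 (R)-2-(pent-4-en-1-yl)oxirane; 5 1,3-bis(benzyloxy)-5-bromobenzene
Product: 7 (R)-1-[3,5-bis(benzyloxy)phenyl]hept-6-en-2-ol, via [3,5-bis(benzyloxy)phenyl]magnesium bromide 6 (not isolated)
Conditions: 5 (1.3 equiv), Mg, I2 (cat.), THF, 50 °C; then CuI (10 mol%), 4, −30 → 0 °C; sat. aq NH4Cl
Reagents that add atoms: none
Why: Magnesium insertion gives the aryl Grignard reagent, and its copper-catalysed SN2 opening of the terminal epoxide at the CH2 carbon forms C4–C4a; the carbinol carbon is not attacked, so C3 keeps the (R) configuration.

Step 3
Reactants: 7 (R)-1-[3,5-bis(benzyloxy)phenyl]hept-6-en-2-ol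
Product: 8 (R)-1-[3,5-bis(benzyloxy)-2-bromophenyl]hept-6-en-2-ol
Conditions: NBS (1.0 equiv), MeCN, −20 → 0 °C, dark
Reagents that add atoms: N-bromosuccinimide, O=C1CCC(=O)N1Br
Why: Electrophilic aromatic bromination of a 3,5-dialkoxy-alkylbenzene goes ortho to the alkyl group and para to one alkoxy group; the doubly activated arene should react far faster than an unactivated terminal olefin in the cold, in the dark and with one equivalent of reagent.

Step 4
Reactants: 8 (R)-1-[3,5-bis(benzyloxy)-2-bromophenyl]hept-6-en-2-ol
Product: 9 (R)-6,8-bis(benzyloxy)-3-(pent-4-en-1-yl)isochroman-1-one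
Conditions: Pd(PPh3)4 (5 mol%), CO (1 atm), K2CO3 (2 equiv), DMF, 90 °C
Reagents that add atoms: carbon monoxide, [C-]#[O+]
Why: Heck-type intramolecular alkoxycarbonylation: zerovalent palladium inserts into the C–Br bond, CO insertion gives the aroylpalladium bromide, and the C3 hydroxyl captures it in a six-membered closure that forms C8a–C1 and C1–O2; with triphenylphosphine under CO this should be faster than direct aryl C–O coupling or any Heck reaction of the remote olefin, and C3 is not involved.

Step 5
Reactants: 9 (R)-6,8-bis(benzyloxy)-3-(pent-4-en-1-yl)isochroman-1-one; 10 hexanal; 11 2-methylpropanoyl bromide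
Product: 13 (S)-1-[(R)-6,8-bis(benzyloxy)-1-oxoisochroman-3-yl]undecan-6-yl 2-methylpropanoate, via rac-1-bromohexyl 2-methylpropanoate 12 (not isolated)
Conditions: 10 + 11 (2.0 equiv each), neat, 0 °C → rt, 1 h; then 9, NiBr2·glyme (10 mol%), chiral bis(oxazoline) (12 mol%), (EtO)2MeSiH (2.5 equiv), K3PO4·H2O (3 equiv), i-Pr2O–DMA, rt
Reagents that add atoms: none
Why: The acyl bromide adds across the aldehyde carbonyl to give racemic 12; the hydrosilane and phosphate turn the ligated nickel bromide into a nickel hydride, which inserts the C4'=C5' olefin of 9 with nickel on the terminal carbon to give a primary C5' alkylnickel. A low-valent (monovalent) nickel species takes the bromine atom from 12, and both enantiomers collapse to the same planar α-acyloxy radical at C6'. The chiral alkylnickel captures this radical and the resulting trivalent dialkylnickel reductively eliminates, forming C5'–C6'; no ring is closed, so no mode of closure applies. The closest known reaction type is the nickel-hydride-catalysed enantioconvergent hydroalkylation of terminal olefins with racemic 1-bromoalkyl esters, including the variant in which aldehyde and acyl bromide make the electrophile in the flask. C6' is controlled by the bis(oxazoline) on nickel, which differentiates the faces of the radical through its acyloxy group against an alkyl group and not through the lengths of the two chains, so the near-identity of pentyl and pentamethylene is no obstacle. C3 lies seven atoms away and should not influence the outcome, so the (3R,6'S) diastereomer is set by the catalyst alone. Linear regiochemistry is needed and is secured by the monosubstituted, unhindered olefin held four methylenes from C3 with no group nearby to draw the metal along the chain; chemoselectivity is secured because the doubly ortho-substituted aryl lactone and the benzyl ethers are inert to silane and nickel hydride at room temperature.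

Step 6
Reactants: 13 (S)-1-[(R)-6,8-bis(benzyloxy)-1-oxoisochroman-3-yl]undecan-6-yl 2-methylpropanoate
Product: 15 (R)-6,8-dihydroxy-3-[(S)-6-hydroxyundecyl]isochroman-1-one, via (S)-1-[(R)-6,8-dihydroxy-1-oxoisochroman-3-yl]undecan-6-yl 2-methylpropanoate 14 (not isolated)
Conditions: H2 (1 atm), 10% Pd/C, THF–MeOH, rt; filter (Celite); K2CO3 (3 equiv), MeOH, 40 °C, under argon; then 1 M HCl to pH 2, rt
Reagents that add atoms: none
Why: Hydrogenolysis cleaves both aryl benzyl ethers without touching the lactone or the ester; in the filtrate, carbonate-mediated transesterification removes the 2-methylpropanoate while the phenolate formed at C6 and C8 deactivates the lactone carbonyl, and acidification recloses any lactone that did open; neither operation touches C3 or C6'.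

## Compound list

1 | (R)-2-(chloromethyl)oxirane | ClC[C@H]1CO1 | starting material
2 | but-3-en-1-ylmagnesium bromide | C=CCC[Mg]Br | starting material
3 | (R)-1-chlorohept-6-en-2-ol (present as its magnesium alkoxide) | C=CCCC[C@@H](O)CCl | intermediate (not isolated)
4 | (R)-2-(pent-4-en-1-yl)oxirane | C=CCCC[C@@H]1CO1 | intermediate
5 | 1,3-bis(benzyloxy)-5-bromobenzene | Brc1cc(OCc2ccccc2)cc(OCc2ccccc2)c1 | starting material
6 | [3,5-bis(benzyloxy)phenyl]magnesium bromide | Br[Mg]c1cc(OCc2ccccc2)cc(OCc2ccccc2)c1 | intermediate (not isolated)
7 | (R)-1-[3,5-bis(benzyloxy)phenyl]hept-6-en-2-ol | C=CCCC[C@@H](O)Cc1cc(OCc2ccccc2)cc(OCc2ccccc2)c1 | intermediate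
8 | (R)-1-[3,5-bis(benzyloxy)-2-bromophenyl]hept-6-en-2-ol | C=CCCC[C@@H](O)Cc1cc(OCc2ccccc2)cc(OCc2ccccc2)c1Br | intermediate
9 | (R)-6,8-bis(benzyloxy)-3-(pent-4-en-1-yl)isochroman-1-one | C=CCCC[C@@H]1Cc2cc(OCc3ccccc3)cc(OCc3ccccc3)c2C(=O)O1 | intermediate
10 | hexanal | CCCCCC=O | starting material
11 | 2-methylpropanoyl bromide | CC(C)C(Br)=O | starting material
12 | rac-1-bromohexyl 2-methylpropanoate | CCCCCC(Br)OC(=O)C(C)C | intermediate (not isolated)
13 | (S)-1-[(R)-6,8-bis(benzyloxy)-1-oxoisochroman-3-yl]undecan-6-yl 2-methylpropanoate | CCCCC[C@H](OC(=O)C(C)C)CCCCC[C@@H]1Cc2cc(OCc3ccccc3)cc(OCc3ccccc3)c2C(=O)O1 | intermediate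
14 | (S)-1-[(R)-6,8-dihydroxy-1-oxoisochroman-3-yl]undecan-6-yl 2-methylpropanoate | CCCCC[C@H](OC(=O)C(C)C)CCCCC[C@@H]1Cc2cc(O)cc(O)c2C(=O)O1 | intermediate (not isolated)
15 | (R)-6,8-dihydroxy-3-[(S)-6-hydroxyundecyl]isochroman-1-one | CCCCC[C@H](O)CCCCC[C@@H]1Cc2cc(O)cc(O)c2C(=O)O1 | target

## Step count and least certain steps

Total step count: 6. Longest linear sequence: 6 steps (1 → 4 → 7 → 8 → 9 → 13 → 15); 2, 5, 10 and 11 enter as commercial compounds.

Step 5 (key step). The most likely failure is incomplete facial discrimination at the C6' radical on this substrate. That would give a mixture of C6' epimers that is hard to separate, because the two centres are far apart. Competing processes are plain reduction or isomerisation of the olefin by the nickel hydride and hydrolysis of 12 by the hydrated base. Fallback: the C6' centre is bought and the chain is joined by olefin metathesis, setting out from 9.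
- Commercial (S)-oct-1-en-3-ol is acylated (2-methylpropanoic anhydride, Et3N, DMAP, CH2Cl2) to (S)-oct-1-en-3-yl 2-methylpropanoate F1.
- Cross-metathesis of 9 with an excess of F1 (second-generation Grubbs catalyst RuCl2(=CHPh)(PCy3)(H2IMes), CH2Cl2, 40 °C) should give (S,E)-1-[(R)-6,8-bis(benzyloxy)-1-oxoisochroman-3-yl]undec-4-en-6-yl 2-methylpropanoate F2, with the same chain length as 13.
- Hydrogenation of the disubstituted olefin with RhCl(PPh3)3 and H2 (benzene–ethanol, rt), which should spare the benzyl ethers and the allylic C–O bond, comes back to the route at 13.

Step 3. Electrophilic bromine may be diverted to the terminal olefin (bromoetherification through the C2 hydroxyl, or addition), or a second bromination may occur at the other ortho position of the arene; either consumes reagent and gives products close in polarity to 8. Fallback: the order of events is changed so that the arene is brominated before any olefin is present, setting out from 6 (made from 5 as in step 2).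
- Copper-catalysed opening of (S)-2-(chloromethyl)oxirane, the commercial enantiomer of 1, gives (S)-1-[3,5-bis(benzyloxy)phenyl]-3-chloropropan-2-ol F3.
- NBS in MeCN gives (S)-1-[3,5-bis(benzyloxy)-2-bromophenyl]-3-chloropropan-2-ol F4.
- Aqueous NaOH closes it to (S)-2-[3,5-bis(benzyloxy)-2-bromobenzyl]oxirane F5.
- Opening of F5 at its CH2 terminus with 2 and CuI (THF, −30 °C, where bromine–magnesium exchange at the aryl bromide is slow) comes back to the route at 8. The change of descriptor from S to R is one of substituent priorities only.

Step 4. Oxidative addition of zerovalent palladium into a C–Br bond that is electron-rich and flanked by two ortho substituents may be slow, so that catalyst deactivation under CO or reductive loss of bromine competes. Fallback: the carboxyl carbon is introduced as an electrophile, setting out from 8.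
- n-BuLi (2.2 equiv, THF, −78 °C) forms the lithium alkoxide and exchanges bromine for lithium.
- CO2, then aq HCl, gives 2,4-bis(benzyloxy)-6-[(R)-2-hydroxyhept-6-en-1-yl]benzoic acid F6.
- F6 closes on warming with TsOH in toluene and comes back to the route at 9.

Step 6. Methanolysis of the hindered 2-methylpropanoate may be slow, and long exposure of the unmasked resorcinol lactone to base invites lactone opening with incomplete reclosure and oxidative degradation of the phenolate. Fallback: the ester is removed before the phenols are unmasked, setting out from 13.
- KOH in MeOH–H2O (60 °C) hydrolyses the 2-methylpropanoate and opens the lactone to 2,4-bis(benzyloxy)-6-[(2R,8S)-2,8-dihydroxytridecyl]benzoic acid F7.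
- Acidification (aq HCl, then TsOH in toluene if needed) recloses the lactone to (R)-6,8-bis(benzyloxy)-3-[(S)-6-hydroxyundecyl]isochroman-1-one F8. Only the C2 hydroxyl can form a six-membered ring; the C8 hydroxyl would need a twelve-membered one.
- Hydrogenolysis (H2, 10% Pd/C, EtOAc, rt) then ends at 15 with no basic operation after deprotection.

## Further compounds

F1 | step 5 | (S)-oct-1-en-3-yl 2-methylpropanoate | CCCCC[C@H](OC(=O)C(C)C)C=C
F2 | step 5 | (S,E)-1-[(R)-6,8-bis(benzyloxy)-1-oxoisochroman-3-yl]undec-4-en-6-yl 2-methylpropanoate | CCCCC[C@H](OC(=O)C(C)C)/C=C/CCC[C@@H]1Cc2cc(OCc3ccccc3)cc(OCc3ccccc3)c2C(=O)O1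
F3 | step 3 | (S)-1-[3,5-bis(benzyloxy)phenyl]-3-chloropropan-2-ol | ClC[C@@H](O)Cc1cc(OCc2ccccc2)cc(OCc2ccccc2)c1
F4 | step 3 | (S)-1-[3,5-bis(benzyloxy)-2-bromophenyl]-3-chloropropan-2-ol | ClC[C@@H](O)Cc1cc(OCc2ccccc2)cc(OCc2ccccc2)c1Br
F5 | step 3 | (S)-2-[3,5-bis(benzyloxy)-2-bromobenzyl]oxirane | Brc1c(C[C@H]2CO2)cc(OCc2ccccc2)cc1OCc1ccccc1
F6 | step 4 | 2,4-bis(benzyloxy)-6-[(R)-2-hydroxyhept-6-en-1-yl]benzoic acid | C=CCCC[C@@H](O)Cc1cc(OCc2ccccc2)cc(OCc2ccccc2)c1C(=O)O
F7 | step 6 | 2,4-bis(benzyloxy)-6-[(2R,8S)-2,8-dihydroxytridecyl]benzoic acid | CCCCC[C@H](O)CCCCC[C@@H](O)Cc1cc(OCc2ccccc2)cc(OCc2ccccc2)c1C(=O)O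
F8 | step 6 | (R)-6,8-bis(benzyloxy)-3-[(S)-6-hydroxyundecyl]isochroman-1-one | CCCCC[C@H](O)CCCCC[C@@H]1Cc2cc(OCc3ccccc3)cc(OCc3ccccc3)c2C(=O)O1
A1 | alternative 1 | methyl 2-[(2R,8S)-2,8-bis(tert-butyldimethylsilyloxy)tridecyl]-4,6-dihydroxybenzoate | CCCCC[C@H](O[Si](C)(C)C(C)(C)C)CCCCC[C@@H](O[Si](C)(C)C(C)(C)C)Cc1cc(O)cc(O)c1C(=O)OC
A2 | alternative 1 | methyl (5R,11S)-5,11-bis(tert-butyldimethylsilyloxy)hexadec-2-ynoate | CCCCC[C@H](O[Si](C)(C)C(C)(C)C)CCCCC[C@@H](O[Si](C)(C)C(C)(C)C)CC#CC(=O)OC
A3 | alternative 1 | 1-methoxy-1,3-bis(trimethylsilyloxy)buta-1,3-diene | COC(O[Si](C)(C)C)=CC(=C)O[Si](C)(C)C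
A4 | alternative 2 | (S)-6,8-dimethoxy-3-vinylisochroman-1-one | C=C[C@@H]1Cc2cc(OC)cc(OC)c2C(=O)O1
A5 | alternative 2 | (E)-2-[4-(methoxycarbonyloxy)but-2-en-1-yl]-4,6-dimethoxybenzoic acid | COC(=O)OC/C=C/Cc1cc(OC)cc(OC)c1C(=O)O
A6 | alternative 2 | (S)-undec-1-en-6-ol | CCCCC[C@H](O)CCCC=C
A7 | alternative 3 | (R)-6,8-bis(benzyloxy)-3-[(S)-6-(tert-butyldimethylsilyloxy)undecyl]isochroman-1-one | CCCCC[C@H](O[Si](C)(C)C(C)(C)C)CCCCC[C@@H]1Cc2cc(OCc3ccccc3)cc(OCc3ccccc3)c2C(=O)O1
A8 | alternative 3 | (2R,8S)-1-[3,5-bis(benzyloxy)phenyl]-8-(tert-butyldimethylsilyloxy)tridecan-2-ol | CCCCC[C@H](O[Si](C)(C)C(C)(C)C)CCCCC[C@@H](O)Cc1cc(OCc2ccccc2)cc(OCc2ccccc2)c1
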